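Percent of the substrate charged is the unit that lets me lay runs of different charge side by side, so I read everything in it.

| flask | substrate | remark | time |
|---|---|---|---|
| ochre | 0.28 M | run made earlier |  |
| green | 0.44 M | run made earlier |  |
| flask | 0.20 M |  | 10 min |

| run | time / min | target / % | substrate / % | side product / % |
|---|---|---|---|---|
| ochre | 3.00 | 19.9 | 78.0 | 1.8 |
| ochre | 6.00 | 37.3 | 60.5 | 3.6 |
| ochre | 10.0 | 52.0 | 42.9 | 4.0 |
| ochre | 12.0 | 59.3 | 36.0 | 4.9 |
| green | 1.00 | 7.5 | 92.6 | 0.9 |
| green | 2.00 | 14.3 | 84.6 | 2.0 |
| green | 5.00 | 32.0 | 65.3 | 2.5 |
| green | 12.0 | 59.2 | 36.4 | 4.9 |

(each reading ± 0.3 percentage points)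

* the species that holds most of what was charged as substrate, at 10 min (substrate / side product / target)
* the largest share itself, whichever of these holds it, in percent of the substrate charged

I read the two tables against each other at their shared last row, 12.0 min. The ochre run, charged at 0.28 M, keeps 36.0% of its substrate, and the green run, charged at 0.44 M, keeps 36.4%, a gap of 0.4 percentage points against a scatter of 0.3 points per reading. So in these runs the remaining share does not follow the charge, and I freeze what stays constant. Averaged over that row, k comes to 0.0847 min⁻¹, where k is the natural logarithm of charged over remaining substrate, divided by time, the apparent first-order rate constant. An earlier row agrees: the green run at 5.00 min keeps 65.3%, which gives 0.0852 min⁻¹.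

The other columns of the ochre row give f, the target's share of what has reacted (the selectivity), as 92.4%.

The flask's charge of 0.20 M lies below both runs, so I carry k one step beyond the readings. My reckoning for the flask at 10 min leaves 42.9% of substrate and makes 52.8% of target, which is more than the substrate.

The forecast names target at 52.4%, on the ground that “Both runs give the same percentage curves despite the different starting concentrations”. My figure stands 0.40 points above its share.

The flask gives target at 52.7%, with 43.1% of substrate beside my 42.9% from k.

    substrate → side product (k = 0.00611 min⁻¹)
    substrate → target (k = 0.0780 min⁻¹)

The ochre run at its last reading, without scatter, holds 58.9% of target; moving only its charge to the flask's leaves 58.9%, while moving only its time to the flask's gives 52.7%. For the same flask left until 15 min, k gives 28.1% of its substrate remaining, and that flask holds 28.3%.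

(The numbers in the tables were generated by integration with constants of no real substance, noise included.)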